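**Retrosynthetic overview**

1. Target 14 is a 2-hydroxy-5-methoxy-1,4-benzoquinone (ring A: C1=O, C2–OH, C3–side chain, C4=O, C5–OMe, C6–H) with an (R)-2-acetoxytridecyl chain (C1'–C13') on C3. The plan rests on the unit ring C3–C1'H2–C2'H(O)–C3': an aryl carbon and an undecyl chain sit on the two carbons of a former vinyl group, and the inner carbon carries oxygen.
2. The C2 hydroxyl is traced back to the epoxide of a 2-methoxy-6-alkylquinone, the quinone to a 1-alkyl-2,3,5-trimethoxybenzene, and the C2' acetate to a secondary alcohol and then a secondary pinacol boronate.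
3. The boronate is cut at two bonds at once, aryl–C1' and C2'–C3', into 1-bromo-2,3,5-trimethoxybenzene, vinylboronic acid pinacol ester and undecylmagnesium bromide (enantioselective palladium-catalysed conjunctive coupling).
4. The aryl bromide comes from 5-bromovanillin by Dakin oxidation and double O-methylation. No ring is built: the benzene ring is bought and becomes quinone ring A late; only a transient epoxide ring is closed and reopened.

Key step: step 4

Assumption: MandyPhos, 1,1'-bis(diphenylphosphino)-2,2'-bis[α-(dimethylamino)benzyl]ferrocene, is sold as both antipodes; the one that gives the R boronate 9 is used, its sense of induction being checked on alcohol 10 (MTPA esters, pilot run) before scale-up.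

**Route**

Step 1
Reactants: 1 5-bromovanillin (3-bromo-4-hydroxy-5-methoxybenzaldehyde)
Product: 3 2-bromo-6-methoxybenzene-1,4-diol, via aryl formate 2 (not isolated)
Conditions: 30% H2O2 (1.2 equiv), NaOH (1.1 equiv), H2O/THF, 0 °C → rt, N2; then HCl to pH 2
Reagents that add atoms: hydrogen peroxide, OO
Why: Dakin oxidation, in which hydroperoxide adds to the aldehyde para to the phenoxide, the electron-rich aryl group migrates to oxygen and the formate 2 is saponified in the same flask.

Step 2
Reactants: 3 2-bromo-6-methoxybenzene-1,4-diol
Product: 4 1-bromo-2,3,5-trimethoxybenzene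
Conditions: Me2SO4 (2.5 equiv), K2CO3, acetone, reflux, N2
Reagents that add atoms: dimethyl sulfate, COS(=O)(=O)OC
Why: Williamson O-methylation of both phenoxides under carbonate base with air excluded, so that the hydroquinone is alkylated before it can be oxidised.

Step 3
Reactants: 5 1-bromoundecane
Product: 6 undecylmagnesium bromide (THF solution, titrated before use)
Conditions: Mg turnings, I2 (cat.), THF, reflux
Reagents that add atoms: magnesium, [Mg]
Why: Grignard reagent formation by insertion of magnesium into the primary C–Br bond.

Step 4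
Reactants: 7 vinylboronic acid pinacol ester; 6 undecylmagnesium bromide; 4 1-bromo-2,3,5-trimethoxybenzene
Product: 9 (R)-2-[1-(2,3,5-trimethoxyphenyl)tridecan-2-yl]-4,4,5,5-tetramethyl-1,3,2-dioxaborolane, via vinyl(undecyl)boronate complex 8 (not isolated)
Conditions: 6 added to 7, THF, 0 °C → rt, 30 min; then NaOSO2CF3 (NaOTf, 2 equiv), Pd(OAc)2 (2 mol%), MandyPhos (2.4 mol%), 4 (limiting), THF, 60 °C, 14 h
Reagents that add atoms: none
Why: The Grignard reagent adds to boron of 7 to give the four-coordinate ate complex 8, while oxidative addition of 4 to zerovalent palladium–MandyPhos and removal of bromide by NaOTf give a cationic divalent arylpalladium that binds the vinyl group of 8. Undecyl then migrates from boron to the boron-bearing carbon C2' anti to palladium (1,2-metallate shift, forming C2'–C3') as the terminal carbon C1' bonds to palladium, and C–C reductive elimination forms aryl–C1' and returns zerovalent palladium. This is the known enantioselective conjunctive cross-coupling of Grignard-derived vinylboron ate complexes with aryl bromides, and no ring is closed. The C2' stereocentre is controlled by the chiral bisphosphine, which fixes the alkene face held by palladium and therefore the face that receives undecyl, the antipode being chosen for R. The step needs the metallate shift to outrun direct Suzuki–Miyaura transfer of vinyl or undecyl and β-hydride elimination, which the wide-bite bidentate ligand, the halide-free cationic palladium and the pinacol ester favour, and the single ortho substituent of 4 keeps oxidative addition feasible. Regiochemistry is inherent, since palladium and hence the aryl group can only end on the terminal vinyl carbon.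

Step 5
Reactants: 9 (R)-2-[1-(2,3,5-trimethoxyphenyl)tridecan-2-yl]-4,4,5,5-tetramethyl-1,3,2-dioxaborolane
Product: 10 (R)-1-(2,3,5-trimethoxyphenyl)tridecan-2-ol
Conditions: 3 M NaOH, 30% H2O2, THF, 0 °C → rt
Reagents that add atoms: hydrogen peroxide, OO
Why: Oxidation of the C–B bond by hydroperoxide, in which the alkyl group shifts from boron to oxygen with retention at C2', so the R configuration passes into the alcohol.

Step 6
Reactants: 10 (R)-1-(2,3,5-trimethoxyphenyl)tridecan-2-ol
Product: 11 (R)-1-(2,3,5-trimethoxyphenyl)tridecan-2-yl acetate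
Conditions: Ac2O, pyridine, DMAP (cat.), CH2Cl2, rt
Reagents that add atoms: acetic anhydride, CC(=O)OC(C)=O
Why: DMAP-catalysed O-acylation that leaves the C2'–O bond untouched and blocks the hydroxyl against later oxa-Michael addition to the quinone.

Step 7
Reactants: 11 (R)-1-(2,3,5-trimethoxyphenyl)tridecan-2-yl acetate
Product: 12 (R)-1-(5-methoxy-3,6-dioxocyclohexa-1,4-dien-1-yl)tridecan-2-yl acetate (a 2-methoxy-6-alkyl-1,4-benzoquinone)
Conditions: (NH4)2Ce(NO3)6 (2.5 equiv), MeCN/H2O (2:1), 0 °C
Reagents that add atoms: water, O
Why: Oxidative demethylation by tetravalent cerium, in which the para-related methoxy groups at aryl C2 and C5 leave as methanol and the para-quinone forms in preference to the ortho-quinone, the acetate being inert.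

Step 8
Reactants: 12 (R)-1-(5-methoxy-3,6-dioxocyclohexa-1,4-dien-1-yl)tridecan-2-yl acetate
Product: 13 (2R)-1-(3-methoxy-2,5-dioxo-7-oxabicyclo[4.1.0]hept-3-en-1-yl)tridecan-2-yl acetate (two cis-epoxide diastereomers)
Conditions: 30% H2O2, Na2CO3, THF/H2O, 0 °C, short contact; pH 7 buffer quench
Reagents that add atoms: hydrogen peroxide, OO
Why: Weitz–Scheffer nucleophilic epoxidation, in which hydroperoxide adds to the unsubstituted carbon of the alkyl-bearing enone and not to the electron-rich methoxy enol-ether alkene, and the enolate closes on O–O; both diastereomers converge in step 9.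

Step 9
Reactants: 13 (2R)-1-(3-methoxy-2,5-dioxo-7-oxabicyclo[4.1.0]hept-3-en-1-yl)tridecan-2-yl acetate
Product: 14 (R)-1-(2-hydroxy-5-methoxy-3,6-dioxocyclohexa-1,4-dien-1-yl)tridecan-2-yl acetate (target)
Conditions: conc. H2SO4 adsorbed on SiO2, CH2Cl2, rt
Reagents that add atoms: none
Why: Acid-catalysed isomerisation of an epoxy-enedione (the reaction type that turns 2-methyl-1,4-naphthoquinone epoxide into its hydroxyquinone), in which enolisation at the epoxide CH and vinylogous opening of the C–O bond at the alkyl-bearing carbon leave the hydroxyl next to the side chain, a supported acid in a non-nucleophilic solvent sparing the acetate.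

**Compound list**

1 | 5-bromovanillin (3-bromo-4-hydroxy-5-methoxybenzaldehyde) | COc1cc(C=O)cc(Br)c1O | starting material
2 | 3-bromo-4-hydroxy-5-methoxyphenyl formate (formed in the flask, not isolated) | COc1cc(OC=O)cc(Br)c1O | intermediate
3 | 2-bromo-6-methoxybenzene-1,4-diol | COc1cc(O)cc(Br)c1O | intermediate
4 | 1-bromo-2,3,5-trimethoxybenzene | COc1cc(Br)c(OC)c(OC)c1 | intermediate
5 | 1-bromoundecane | CCCCCCCCCCCBr | starting material
6 | undecylmagnesium bromide | CCCCCCCCCCC[Mg]Br | intermediate
7 | vinylboronic acid pinacol ester (4,4,5,5-tetramethyl-2-vinyl-1,3,2-dioxaborolane) | C=CB1OC(C)(C)C(C)(C)O1 | starting material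
8 | bromomagnesium undecyl(vinyl)(pinacolato)borate (formed in the flask, not isolated) | CCCCCCCCCCC[B-]1(C=C)OC(C)(C)C(C)(C)O1.[Mg+]Br | intermediate
9 | (R)-2-[1-(2,3,5-trimethoxyphenyl)tridecan-2-yl]-4,4,5,5-tetramethyl-1,3,2-dioxaborolane | CCCCCCCCCCC[C@H](Cc1cc(OC)cc(OC)c1OC)B1OC(C)(C)C(C)(C)O1 | intermediate
10 | (R)-1-(2,3,5-trimethoxyphenyl)tridecan-2-ol | CCCCCCCCCCC[C@H](Cc1cc(OC)cc(OC)c1OC)O | intermediate
11 | (R)-1-(2,3,5-trimethoxyphenyl)tridecan-2-yl acetate | CCCCCCCCCCC[C@H](Cc1cc(OC)cc(OC)c1OC)OC(C)=O | intermediate
12 | (R)-1-(5-methoxy-3,6-dioxocyclohexa-1,4-dien-1-yl)tridecan-2-yl acetate | CCCCCCCCCCC[C@H](CC1=CC(=O)C=C(OC)C1=O)OC(C)=O | intermediate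
13 | (2R)-1-(3-methoxy-2,5-dioxo-7-oxabicyclo[4.1.0]hept-3-en-1-yl)tridecan-2-yl acetate (both cis-epoxide diastereomers, epoxide carbons left undefined) | CCCCCCCCCCC[C@H](CC12OC1C(=O)C=C(OC)C2=O)OC(C)=O | intermediate
14 | (R)-1-(2-hydroxy-5-methoxy-3,6-dioxocyclohexa-1,4-dien-1-yl)tridecan-2-yl acetate | CCCCCCCCCCC[C@H](CC1=C(O)C(=O)C=C(OC)C1=O)OC(C)=O | target

**Step count**

Total: 9 steps. Longest linear sequence: 8 steps (steps 1, 2, 4, 5, 6, 7, 8, 9 from 5-bromovanillin 1). Step 3 is a one-step side branch that joins at step 4.

**Steps most likely to fail**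

Step 4. Oxidative addition of the electron-rich, ortho-methoxylated bromide may be slow, so that direct Suzuki–Miyaura transfer or protodeboronation of the ate complex competes, or facial discrimination in the metallate shift may be insufficient. The fallback sets out from aryl bromide 4 and comes back at alcohol 10, replacing the coupling by epoxide opening. 1-Tridecene is epoxidised with mCPBA to racemic 2-undecyloxirane F1. Hydrolytic kinetic resolution of F1 with 0.55 equiv of water and (salen)Co(OAc), the acetate of the trivalent cobalt complex of N,N'-bis(3,5-di-tert-butylsalicylidene)cyclohexane-1,2-diamine (antipode that leaves the R epoxide), gives (R)-2-undecyloxirane F2. Bromide 4 is converted with Mg in THF into (2,3,5-trimethoxyphenyl)magnesium bromide F3. CuI-catalysed opening of F2 by F3 at the CH2 terminus (THF, −20 → 0 °C) should give 10, with the stereocentre taken unchanged from the epoxide.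

Step 8. Hydroperoxide or hydroxide may attack the methoxy-bearing carbon with loss of methoxide, the acetate may be cleaved, or base may form the quinone methide tautomer and expel the homobenzylic acetate. The fallback sets out from quinone 12 and comes back at target 14, using acid throughout. Thiele–Winter acetoxylation (Ac2O, cat. H2SO4, rt) adds acetate para to the methoxy group and should give (R)-1-(2,3,6-triacetoxy-5-methoxyphenyl)tridecan-2-yl acetate F4. The three aryl acetates are then cleaved selectively over the alkyl acetate (NH4OAc, aqueous MeOH, rt) to (R)-1-(2,3,6-trihydroxy-5-methoxyphenyl)tridecan-2-yl acetate F5. F5 is not isolated and is oxidised by air in the same flask to 14.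

Step 9. The acid may open the epoxide at the tertiary carbon with participation of the neighbouring acetate, or cleave the acetate, instead of enolising at the epoxide CH. The fallback sets out from epoxide 13 and comes back at target 14, using base and a protecting-group exchange. K2CO3 in MeOH isomerises the epoxide through the enolate and removes the acetate, to give 2-hydroxy-3-[(R)-2-hydroxytridecyl]-5-methoxy-1,4-benzoquinone F6 as its stable anion. Ac2O/pyridine then gives (R)-1-(2-acetoxy-5-methoxy-3,6-dioxocyclohexa-1,4-dien-1-yl)tridecan-2-yl acetate F7. The labile vinylogous-anhydride acetate on the ring is removed selectively with NaHCO3 in aqueous MeOH at 0 °C to give 14.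

**Further compounds**

F1 | step 4 | racemic 2-undecyloxirane | CCCCCCCCCCCC1CO1
F2 | step 4 | (R)-2-undecyloxirane | CCCCCCCCCCC[C@@H]1CO1
F3 | step 4 | (2,3,5-trimethoxyphenyl)magnesium bromide | COc1cc([Mg]Br)c(OC)c(OC)c1
F4 | step 8 | (R)-1-(2,3,6-triacetoxy-5-methoxyphenyl)tridecan-2-yl acetate | CCCCCCCCCCC[C@H](Cc1c(OC(C)=O)c(OC(C)=O)cc(OC)c1OC(C)=O)OC(C)=O
F5 | step 8 | (R)-1-(2,3,6-trihydroxy-5-methoxyphenyl)tridecan-2-yl acetate | CCCCCCCCCCC[C@H](Cc1c(O)c(O)cc(OC)c1O)OC(C)=O
F6 | step 9 | 2-hydroxy-3-[(R)-2-hydroxytridecyl]-5-methoxy-1,4-benzoquinone | CCCCCCCCCCC[C@H](CC1=C(O)C(=O)C=C(OC)C1=O)O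
F7 | step 9 | (R)-1-(2-acetoxy-5-methoxy-3,6-dioxocyclohexa-1,4-dien-1-yl)tridecan-2-yl acetate | CCCCCCCCCCC[C@H](CC1=C(OC(C)=O)C(=O)C=C(OC)C1=O)OC(C)=O
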